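The target is cut through ring C of the flavan-3-ol half (unit E): its O1–C2 and C3–C4 bonds are made together by a chiral-acid-catalysed hetero-Diels–Alder reaction between an ortho-quinone methide and an (E)-enol acetate. This exploits the all-trans C2/C3/C4 array of unit E, whose C4 carries C6 of the flavan-3,4-diol half (unit T): one operation closes ring C and sets all three stereocentres. The precursor is an ortho-hydroxybenzhydrol linking a ketal-protected pyrogallol ring (future ring A of unit E) to C6 of a benzylated (2R,3R)-dihydroflavonol; the C4 ketone of unit T is kept until the last step, where NaBH4 gives the 3,4-trans diol.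

Key step: step 15

Assumption: the sense of facial induction of the phosphoric acid on this benzhydrol cannot be predicted with confidence; (R)-TRIP is written, and its enantiomer would be used if a model cycloaddition shows the opposite sense.

Remark on descriptors: target unit T is (2R,3S,4R), unit E is (2S,3R,4S). In the benzylated compounds 22 and 23 the same geometry at C4 of unit E is labelled 4R, because O-benzylation changes the CIP ranking of the two aryl groups.

Remark on design:
- The ring A formyl group of unit T is unmasked only after the chalcone chemistry (carried as bromide, then vinyl), because a free aryl aldehyde would compete in the aldol condensation.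
- The catechol of unit E is tied back as a diphenylmethylene ketal, which is one step from pyrogallol and leaves the quinone methide oxygen unhindered.
- The acetate is removed under acid, because the 3-benzyloxychromanone of unit T is base-sensitive.
- The enol acetate is made by a stereoretentive coupling, so that no (Z)-isomer reaches the key step.

Step 1
Reactants: 1 gallacetophenone (1-(2,3,4-trihydroxyphenyl)ethan-1-one)
Product: 2 1-[3,4-bis(benzyloxy)-2-hydroxyphenyl]ethan-1-one
Conditions: BnBr (2.1 eq), K2CO3 (2.2 eq), acetone, reflux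
Reagents that add atoms: benzyl bromide, BrCc1ccccc1
Why: Williamson etherification; the 2-OH is hydrogen-bonded to the acetyl carbonyl and resists alkylation under carbonate conditions, so only the 3- and 4-OH should be benzylated.

Step 2
Reactants: 2 1-[3,4-bis(benzyloxy)-2-hydroxyphenyl]ethan-1-one
Product: 3 1-[3,4-bis(benzyloxy)-5-bromo-2-hydroxyphenyl]ethan-1-one
Conditions: NBS (1.05 eq), MeCN, 0 °C to rt
Reagents that add atoms: N-bromosuccinimide, O=C1CCC(=O)N1Br
Why: Electrophilic aromatic bromination; C5 is para to the free phenol, ortho to the 4-benzyloxy group and meta to the acetyl group, so all directing effects converge on it.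

Step 3
Reactants: 3 1-[3,4-bis(benzyloxy)-5-bromo-2-hydroxyphenyl]ethan-1-one
Product: 4 1-[3,4-bis(benzyloxy)-5-bromo-2-(methoxymethoxy)phenyl]ethan-1-one
Conditions: NaH (1.2 eq), MOMCl (1.5 eq), DMF, 0 °C to rt
Reagents that add atoms: chloromethyl methyl ether, COCCl
Why: Williamson-type O-alkylation of the sodium phenoxide; the MOM ether blocks the phenol so that the later basic peroxide step epoxidises the enone without cyclising it to a flavonol.

Step 4
Reactants: 4 1-[3,4-bis(benzyloxy)-5-bromo-2-(methoxymethoxy)phenyl]ethan-1-one; 5 4-(benzyloxy)benzaldehyde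
Product: 6 (E)-1-[3,4-bis(benzyloxy)-5-bromo-2-(methoxymethoxy)phenyl]-3-[4-(benzyloxy)phenyl]prop-2-en-1-one
Conditions: KOH (50% aq.), EtOH/THF, rt
Reagents that add atoms: none
Why: Claisen–Schmidt aldol condensation; the acetophenone enolate adds to the non-enolisable aldehyde and E1cB dehydration gives the (E)-enone, the aryl bromide standing in for a formyl group that would compete as an electrophile.

Step 5
Reactants: 6 (E)-chalcone
Product: 7 [(2R,3S)-3-(4-benzyloxyphenyl)oxiran-2-yl][3,4-bis(benzyloxy)-5-bromo-2-(methoxymethoxy)phenyl]methanone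
Conditions: immobilised poly-L-leucine, urea–H2O2, DBU, THF, rt
Reagents that add atoms: urea–hydrogen peroxide, NC(N)=O.OO
Why: Juliá–Colonna asymmetric nucleophilic epoxidation; the helical poly-L-leucine binds the hydroperoxide–enone adduct and delivers oxygen to one enone face, which is expected to give the (2R,3S)-trans-epoxide and so sets the future C3 of unit T.

Step 6
Reactants: 7 (2R,3S)-epoxy ketone MOM ether
Product: 9 (2R,3R)-7,8-bis(benzyloxy)-2-[4-(benzyloxy)phenyl]-6-bromo-3-hydroxychroman-4-one, via free-phenol epoxy ketone 8 (not isolated)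
Conditions: conc. HCl (cat.), MeOH/THF, 50 °C
Reagents that add atoms: none
Why: Acid-catalysed MOM cleavage followed by 6-endo epoxide opening by the freed phenol at the 4-benzyloxybenzylic carbon; C3 keeps the configuration of the epoxide α-carbon and C2 forms with inversion (or, if the opening is cation-like, under the thermodynamic preference) to give the diequatorial 2,3-trans ring.

Step 7
Reactants: 9 (2R,3R)-6-bromo-3-hydroxy dihydroflavonol
Product: 10 (2R,3R)-3,7,8-tris(benzyloxy)-2-[4-(benzyloxy)phenyl]-6-bromochroman-4-one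
Conditions: BnOC(=NH)CCl3 (2 eq), TfOH (0.1 eq), CH2Cl2/cyclohexane, 0 °C to rt
Reagents that add atoms: benzyl 2,2,2-trichloroacetimidate, N=C(OCc1ccccc1)C(Cl)(Cl)Cl
Why: Acid-catalysed O-benzylation with a trichloroacetimidate donor; it avoids the bases that would enolise C3 and open or oxidise the dihydroflavonol.

Step 8
Reactants: 10 (2R,3R)-6-bromo-3-O-benzyl dihydroflavonol
Product: 11 (2R,3R)-3,7,8-tris(benzyloxy)-2-[4-(benzyloxy)phenyl]-6-ethenylchroman-4-one
Conditions: Bu3SnCH=CH2 (1.3 eq), Pd(PPh3)4 (5 mol%), toluene, 100 °C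
Reagents that add atoms: tributyl(vinyl)stannane, C=C[Sn](CCCC)(CCCC)CCCC
Why: Stille cross-coupling; it runs under neutral conditions that leave the stereocentre α to the ketone untouched and installs a vinyl group as a latent aldehyde.

Step 9
Reactants: 11 (2R,3R)-6-ethenyl dihydroflavonol
Product: 13 (2R,3R)-3,7,8-tris(benzyloxy)-2-[4-(benzyloxy)phenyl]-4-oxochromane-6-carbaldehyde, via vicinal diol 12 (not isolated)
Conditions: OsO4 (2 mol%), NaIO4 (4 eq), 2,6-lutidine (2 eq), dioxane/H2O 3:1, rt
Reagents that add atoms: osmium tetroxide, O=[Os](=O)(=O)=O (oxygen donor, regenerated by sodium periodate, [Na+].[O-]I(=O)(=O)=O)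
Why: Lemieux–Johnson oxidation (dihydroxylation of the styrene, then periodate glycol cleavage); the vinyl group is the only alkene, and the benzyl ethers and the ketone are inert.

Step 10
Reactants: 14 pyrogallol
Product: 15 2,2-diphenyl-1,3-benzodioxol-4-ol
Conditions: Ph2CCl2 (1.1 eq), neat, 170 °C
Reagents that add atoms: dichlorodiphenylmethane, ClC(Cl)(c1ccccc1)c1ccccc1
Why: Ketalisation of a catechol with a gem-dichloride (double nucleophilic substitution); only adjacent hydroxyls can close the five-membered ring, so the symmetric triol should give one ketal with a single free phenol.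

Step 11
Reactants: 15 2,2-diphenyl-1,3-benzodioxol-4-ol; 13 (2R,3R)-dihydroflavonol 6-carbaldehyde
Product: 17 (2R,3R)-3,7,8-tris(benzyloxy)-2-[4-(benzyloxy)phenyl]-6-[hydroxy(4-hydroxy-2,2-diphenyl-1,3-benzodioxol-5-yl)methyl]chroman-4-one (both carbinol epimers), via magnesium phenoxide 16 (not isolated)
Conditions: 15 (1.5 eq), EtMgBr (1.5 eq), Et2O, 0 °C, solvent exchanged for CH2Cl2; then 13 (1.0 eq), CH2Cl2, rt
Reagents that add atoms: none
Why: Ortho-specific hydroxyalkylation of a magnesium phenoxide; magnesium holds phenoxide oxygen and aldehyde in a six-membered transition state in a non-coordinating solvent, so the only free ortho carbon attacks the aldehyde while the hindered ketone is left alone, and the new carbinol centre needs no control because step 15 planarises it.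

Step 12
Reactants: 5 4-(benzyloxy)benzaldehyde
Product: 18 (E)-2-{2-[4-(benzyloxy)phenyl]ethenyl}-4,4,5,5-tetramethyl-1,3,2-dioxaborolane
Conditions: CH2(Bpin)2 (1.2 eq), LiTMP (1.2 eq), THF, 0 °C; then 5, −78 °C to rt
Reagents that add atoms: bis(4,4,5,5-tetramethyl-1,3,2-dioxaborolan-2-yl)methane, CC1(C)OB(CB2OC(C)(C)C(C)(C)O2)OC1(C)C
Why: Boron–Wittig olefination; the lithiated geminal bis(boronate) adds to the aldehyde and syn-elimination of the boron–oxygen fragment should give the trans-alkenylboronate.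

Step 13
Reactants: 18 (E)-alkenylboronic acid pinacol ester
Product: 19 potassium (E)-{2-[4-(benzyloxy)phenyl]ethenyl}trifluoroborate
Conditions: KHF2 (4 eq, aq.), MeOH, rt
Reagents that add atoms: potassium hydrogen difluoride, [K+].F[H-]F
Why: Conversion of a pinacol boronate into a trifluoroborate salt; fluoride displaces the diol from boron and the alkene geometry is not involved.

Step 14
Reactants: 19 potassium (E)-alkenyltrifluoroborate
Product: 20 (E)-2-[4-(benzyloxy)phenyl]ethenyl acetate
Conditions: AcOH (2 eq), CuBr (10 mol%), DMAP (20 mol%), 4 Å MS, O2 (1 atm), CH2Cl2, 40 °C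
Reagents that add atoms: acetic acid, CC(=O)O
Why: Copper-catalysed oxidative C–O coupling of an alkenyltrifluoroborate with a carboxylic acid (Chan–Lam type); transmetalation and reductive elimination retain the alkene geometry, so the (E)-enol ester should form free of the (Z)-isomer.

Step 15
Reactants: 17 ortho-hydroxybenzhydrol; 20 (E)-2-[4-(benzyloxy)phenyl]ethenyl acetate
Product: 22 benzylated dimer: unit T (2R,3R)-3,7,8-tris(benzyloxy)-2-(4-benzyloxyphenyl)chroman-4-one joined through C6 to C4 of unit E, a (2S,3R,4R)-3-acetoxy-2-(4-benzyloxyphenyl)flavan with 7,8-O,O-diphenylmethylene ketal (2,3-trans-3,4-trans), via ortho-quinone methide 21 (not isolated)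
Conditions: 20 (3 eq), (R)-TRIP [(R)-3,3'-bis(2,4,6-triisopropylphenyl)-1,1'-binaphthyl-2,2'-diyl hydrogen phosphate] (10 mol%), 4 Å MS, CH2Cl2, 0 °C to rt
Reagents that add atoms: none
Why: The phosphoric acid protonates the benzhydrol hydroxyl, water leaves and the (E)-ortho-quinone methide 21 stays hydrogen-bonded to the chiral phosphate; the enol acetate then adds across its O=C–C=C unit in a concerted, asynchronous inverse-demand hetero-Diels–Alder reaction, the acetoxy-bearing carbon attacking the methide carbon (C3–C4) while the quinone oxygen closes on the developing 4-benzyloxybenzylic cation centre (O1–C2). The closest known reaction type is the chiral phosphoric acid-catalysed [4+2] cycloaddition of ortho-quinone methides from ortho-hydroxybenzhydrols with β-substituted electron-rich styrenes, the enol ester being the only extension. Ring C of unit E is closed by the cycloaddition itself, two σ bonds forming in one suprafacial event, not by a separate cyclisation. C4 is set by the catalyst, which shields one face of the planar methide (the stereocentres of unit T are too remote to matter); C3 and C2 follow from C4 through the aryl-endo transition state and the (E)-geometry of the alkene, which translate into 3,4-trans and 2,3-trans. The step needs regioselectivity (aryl at C2, oxygen at C3), secured because the 4-benzyloxyphenyl group stabilises positive charge far better than the weakly donating acetoxy group, and chemoselectivity for the one ring that can form a quinone methide, secured because unit T has no free phenol and its ring A is deactivated by the C4 ketone.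

Step 16
Reactants: 22 benzylated dimer 3-O-acetate
Product: 23 benzylated dimer with free 3-OH on unit E (unit E 2S,3R,4R; unit T 2R,3R ketone)
Conditions: HCl (1.25 M in MeOH), CH2Cl2/MeOH, rt
Reagents that add atoms: none
Why: Acid-catalysed transesterification (methanolysis) of the acetate; acid is preferred to carbonate or methoxide because the 3-benzyloxychromanone of unit T could enolise and ring-open under base, and any early loss of the ketal would be harmless since step 17 removes it.

Step 17
Reactants: 23 benzylated dimer alcohol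
Product: 24 (2R,3R)-3,7,8-trihydroxy-2-(4-hydroxyphenyl)-6-[(2S,3R,4S)-3,7,8-trihydroxy-2-(4-hydroxyphenyl)-3,4-dihydro-2H-chromen-4-yl]chroman-4-one
Conditions: H2 (1 atm), Pd(OH)2/C, THF/MeOH 1:1, rt
Reagents that add atoms: none
Why: Catalytic hydrogenolysis of the five benzyl ethers and the diphenylmethylene ketal; the ketone, deactivated as a vinylogous ester by O1 and the 7-oxygen, should survive, and doing this before the reduction avoids hydrogenolysis of a benzylic 4-hydroxyl.

Step 18
Reactants: 24 dimeric dihydroflavonol ketone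
Product: 25 (2R,3S,4R)-6-[(2S,3R,4S)-3,7,8-trihydroxy-2-(4-hydroxyphenyl)-3,4-dihydro-2H-chromen-4-yl]-2-(4-hydroxyphenyl)-3,4-dihydro-2H-chromene-3,4,7,8-tetrol (target)
Conditions: NaBH4 (4 eq), MeOH, 0 °C, argon; then pH 6 buffer
Reagents that add atoms: none
Why: Hydride reduction of the dihydroflavonol ketone; axial delivery to the half-chair that has the 2-aryl and 3-hydroxyl groups equatorial gives the equatorial 4-hydroxyl trans to the 3-hydroxyl, the usual outcome for NaBH4 and 2,3-trans-dihydroflavonols, which sets C4 of unit T as R.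

Compound list
1 | gallacetophenone, 1-(2,3,4-trihydroxyphenyl)ethan-1-one | CC(=O)c1ccc(O)c(O)c1O | starting material
2 | 1-[3,4-bis(benzyloxy)-2-hydroxyphenyl]ethan-1-one | CC(=O)c1ccc(OCc2ccccc2)c(OCc2ccccc2)c1O | intermediate
3 | 1-[3,4-bis(benzyloxy)-5-bromo-2-hydroxyphenyl]ethan-1-one | CC(=O)c1cc(Br)c(OCc2ccccc2)c(OCc2ccccc2)c1O | intermediate
4 | 1-[3,4-bis(benzyloxy)-5-bromo-2-(methoxymethoxy)phenyl]ethan-1-one | CC(=O)c1cc(Br)c(OCc2ccccc2)c(OCc2ccccc2)c1OCOC | intermediate
5 | 4-(benzyloxy)benzaldehyde | O=Cc1ccc(OCc2ccccc2)cc1 | starting material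
6 | (E)-1-[3,4-bis(benzyloxy)-5-bromo-2-(methoxymethoxy)phenyl]-3-[4-(benzyloxy)phenyl]prop-2-en-1-one | COCOc1c(C(=O)/C=C/c2ccc(OCc3ccccc3)cc2)cc(Br)c(OCc2ccccc2)c1OCc1ccccc1 | intermediate
7 | [(2R,3S)-3-(4-benzyloxyphenyl)oxiran-2-yl][3,4-bis(benzyloxy)-5-bromo-2-(methoxymethoxy)phenyl]methanone | COCOc1c(C(=O)[C@@H]2O[C@H]2c2ccc(OCc3ccccc3)cc2)cc(Br)c(OCc2ccccc2)c1OCc1ccccc1 | intermediate
8 | [(2R,3S)-3-(4-benzyloxyphenyl)oxiran-2-yl][3,4-bis(benzyloxy)-5-bromo-2-hydroxyphenyl]methanone | Oc1c(C(=O)[C@@H]2O[C@H]2c2ccc(OCc3ccccc3)cc2)cc(Br)c(OCc2ccccc2)c1OCc1ccccc1 | intermediate (not isolated)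
9 | (2R,3R)-7,8-bis(benzyloxy)-2-[4-(benzyloxy)phenyl]-6-bromo-3-hydroxychroman-4-one | c1ccc(COc2ccc([C@H]3Oc4c(cc(Br)c(OCc5ccccc5)c4OCc4ccccc4)C(=O)[C@@H]3O)cc2)cc1 | intermediate
10 | (2R,3R)-3,7,8-tris(benzyloxy)-2-[4-(benzyloxy)phenyl]-6-bromochroman-4-one | c1ccc(COc2ccc([C@H]3Oc4c(cc(Br)c(OCc5ccccc5)c4OCc4ccccc4)C(=O)[C@@H]3OCc3ccccc3)cc2)cc1 | intermediate
11 | (2R,3R)-3,7,8-tris(benzyloxy)-2-[4-(benzyloxy)phenyl]-6-ethenylchroman-4-one | c1ccc(COc2ccc([C@H]3Oc4c(cc(C=C)c(OCc5ccccc5)c4OCc4ccccc4)C(=O)[C@@H]3OCc3ccccc3)cc2)cc1 | intermediate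
12 | (2R,3R)-3,7,8-tris(benzyloxy)-2-[4-(benzyloxy)phenyl]-6-(1,2-dihydroxyethyl)chroman-4-one (carbinol epimers) | c1ccc(COc2ccc([C@H]3Oc4c(cc(C(O)CO)c(OCc5ccccc5)c4OCc4ccccc4)C(=O)[C@@H]3OCc3ccccc3)cc2)cc1 | intermediate (not isolated)
13 | (2R,3R)-3,7,8-tris(benzyloxy)-2-[4-(benzyloxy)phenyl]-4-oxochromane-6-carbaldehyde | c1ccc(COc2ccc([C@H]3Oc4c(cc(C=O)c(OCc5ccccc5)c4OCc4ccccc4)C(=O)[C@@H]3OCc3ccccc3)cc2)cc1 | intermediate
14 | pyrogallol | Oc1cccc(O)c1O | starting material
15 | 2,2-diphenyl-1,3-benzodioxol-4-ol | Oc1cccc2OC(c3ccccc3)(c3ccccc3)Oc12 | intermediate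
16 | bromomagnesium 2,2-diphenyl-1,3-benzodioxol-4-olate | Br[Mg]Oc1cccc2OC(c3ccccc3)(c3ccccc3)Oc12 | intermediate (not isolated)
17 | (2R,3R)-3,7,8-tris(benzyloxy)-2-[4-(benzyloxy)phenyl]-6-[hydroxy(4-hydroxy-2,2-diphenyl-1,3-benzodioxol-5-yl)methyl]chroman-4-one (carbinol epimers) | c1ccc(COc2ccc([C@H]3Oc4c(cc(C(O)c5ccc6OC(c7ccccc7)(c7ccccc7)Oc6c5O)c(OCc5ccccc5)c4OCc4ccccc4)C(=O)[C@@H]3OCc3ccccc3)cc2)cc1 | intermediate
18 | (E)-2-{2-[4-(benzyloxy)phenyl]ethenyl}-4,4,5,5-tetramethyl-1,3,2-dioxaborolane | CC1(C)OB(/C=C/c2ccc(OCc3ccccc3)cc2)OC1(C)C | intermediate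
19 | potassium (E)-{2-[4-(benzyloxy)phenyl]ethenyl}trifluoroborate | [K+].F[B-](F)(F)/C=C/c1ccc(OCc2ccccc2)cc1 | intermediate
20 | (E)-2-[4-(benzyloxy)phenyl]ethenyl acetate | CC(=O)O/C=C/c1ccc(OCc2ccccc2)cc1 | intermediate
21 | (2R,3R)-3,7,8-tris(benzyloxy)-2-[4-(benzyloxy)phenyl]-6-[(E)-(4-oxo-2,2-diphenyl-1,3-benzodioxol-5(4H)-ylidene)methyl]chroman-4-one (ortho-quinone methide) | c1ccc(COc2ccc([C@H]3Oc4c(cc(/C=C5\C=CC6=C(C5=O)OC(c7ccccc7)(c7ccccc7)O6)c(OCc5ccccc5)c4OCc4ccccc4)C(=O)[C@@H]3OCc3ccccc3)cc2)cc1 | intermediate (not isolated)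
22 | benzylated dimer, unit E (2S,3R,4R) 3-O-acetate with 7,8-diphenylmethylene ketal, unit T (2R,3R) C4 ketone | c1ccc(COc2ccc([C@H]3Oc4c(cc([C@H]5c6ccc7OC(c8ccccc8)(c8ccccc8)Oc7c6O[C@@H](c6ccc(OCc7ccccc7)cc6)[C@@H]5OC(C)=O)c(OCc5ccccc5)c4OCc4ccccc4)C(=O)[C@@H]3OCc3ccccc3)cc2)cc1 | intermediate
23 | benzylated dimer, unit E (2S,3R,4R) 3-OH, unit T (2R,3R) C4 ketone | c1ccc(COc2ccc([C@H]3Oc4c(cc([C@H]5c6ccc7OC(c8ccccc8)(c8ccccc8)Oc7c6O[C@@H](c6ccc(OCc7ccccc7)cc6)[C@@H]5O)c(OCc5ccccc5)c4OCc4ccccc4)C(=O)[C@@H]3OCc3ccccc3)cc2)cc1 | intermediate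
24 | (2R,3R)-3,7,8-trihydroxy-2-(4-hydroxyphenyl)-6-[(2S,3R,4S)-3,7,8-trihydroxy-2-(4-hydroxyphenyl)-3,4-dihydro-2H-chromen-4-yl]chroman-4-one | Oc1ccc([C@H]2Oc3c(cc([C@H]4c5ccc(O)c(O)c5O[C@@H](c5ccc(O)cc5)[C@@H]4O)c(O)c3O)C(=O)[C@@H]2O)cc1 | intermediate
25 | (2R,3S,4R)-6-[(2S,3R,4S)-3,7,8-trihydroxy-2-(4-hydroxyphenyl)-3,4-dihydro-2H-chromen-4-yl]-2-(4-hydroxyphenyl)-3,4-dihydro-2H-chromene-3,4,7,8-tetrol | Oc1ccc([C@H]2Oc3c(cc([C@H]4c5ccc(O)c(O)c5O[C@@H](c5ccc(O)cc5)[C@@H]4O)c(O)c3O)[C@@H](O)[C@@H]2O)cc1 | target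

Total step count: 18. Longest linear sequence: 14 steps (steps 1–9, 11, 15–18, from gallacetophenone).

Steps most likely to fail

Step 15. The acetoxy group may compete with the aryl group in polarising the alkene, reversing the regiochemistry, or the catalyst may give poor facial or endo/exo selectivity. The fallback builds ring C of unit E stepwise; it sets out from 17 (with 19) and returns at 23.
- Trifluoroborate 19 would be hydrolysed (silica gel, water) to (E)-{2-[4-(benzyloxy)phenyl]ethenyl}boronic acid F1.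
- A chiral 3,3'-dibromo-BINOL catalyst (molecular sieves, an alcohol to form the boronate ester in the flask) would mediate asymmetric conjugate addition of the alkenyl group to the ortho-quinone methide released from 17. This is a known reaction type that forms only C3–C4 and should give the (E)-1,1-diaryl-3-arylpropene phenol F2, with the future C4 set by the catalyst.
- Sharpless asymmetric dihydroxylation with (DHQD)2PHAL as ligand would give the (1R,2R)-syn-diol F3 under reagent control. K2OsO2(OH)4 with NMO as co-oxidant in acetone/H2O is chosen so that the free phenol is not exposed to K3Fe(CN)6.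
- TsOH in CH2Cl2 would ionise the 4-benzyloxybenzylic hydroxyl, and the phenol would close the six-membered ring to the all-equatorial flavan-3-ol 23.

Step 11. The magnesium alkoxide of the product may eliminate to the quinone methide and be arylated a second time, or the phenoxide may enolise the dihydroflavonol. The fallback sets out from 13 and 15 and returns at 17.
- The two would be condensed with PhB(OH)2 (cat. EtCO2H, toluene, reflux, water removal) in a boron-templated ortho-hydroxyalkylation, in which boron tethers phenol and aldehyde and traps the product as the cyclic 2-phenyl-4H-1,3,2-benzodioxaborin F4.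
- Transesterification with propane-1,3-diol (THF, rt) would then release benzhydrol 17.

Step 6. Under protic acid the benzylic cation from the epoxide may undergo aroyl migration (towards isoflavone-type products) or 5-exo closure instead of the 6-endo ring closure. The fallback uses a sulfur relay; it sets out from 7 and returns at 9.
- BnSH and SnCl4 (CH2Cl2, −20 °C) would open the epoxide at the benzylic carbon and remove the MOM group, giving (2S)-1-[3,4-bis(benzyloxy)-5-bromo-2-hydroxyphenyl]-3-[4-(benzyloxy)phenyl]-3-(benzylsulfanyl)-2-hydroxypropan-1-one F5 (C3 epimers; C2 geometry retained from 7, the descriptor changing only through the sulfur substituent).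
- AgBF4 (CH2Cl2, 0 °C) would then activate the sulfide as a leaving group, so that the phenol closes the pyranone ring to the trans-dihydroflavonol 9.

Further compounds
F1 | step 15 | (E)-{2-[4-(benzyloxy)phenyl]ethenyl}boronic acid | OB(O)/C=C/c1ccc(OCc2ccccc2)cc1
F2 | step 15 | (2R,3R)-3,7,8-tris(benzyloxy)-2-[4-(benzyloxy)phenyl]-6-[(1R,2E)-3-[4-(benzyloxy)phenyl]-1-(4-hydroxy-2,2-diphenyl-1,3-benzodioxol-5-yl)prop-2-en-1-yl]chroman-4-one | c1ccc(COc2ccc([C@H]3Oc4c(cc([C@H](/C=C/c5ccc(OCc6ccccc6)cc5)c5ccc6OC(c7ccccc7)(c7ccccc7)Oc6c5O)c(OCc5ccccc5)c4OCc4ccccc4)C(=O)[C@@H]3OCc3ccccc3)cc2)cc1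
F3 | step 15 | (2R,3R)-3,7,8-tris(benzyloxy)-2-[4-(benzyloxy)phenyl]-6-[(1R,2R,3R)-3-[4-(benzyloxy)phenyl]-2,3-dihydroxy-1-(4-hydroxy-2,2-diphenyl-1,3-benzodioxol-5-yl)propyl]chroman-4-one | c1ccc(COc2ccc([C@H]3Oc4c(cc([C@H]([C@@H](O)[C@H](O)c5ccc(OCc6ccccc6)cc5)c5ccc6OC(c7ccccc7)(c7ccccc7)Oc6c5O)c(OCc5ccccc5)c4OCc4ccccc4)C(=O)[C@@H]3OCc3ccccc3)cc2)cc1
F4 | step 11 | 2-phenyl-4H-1,3,2-benzodioxaborin from 13, 15 and PhB(OH)2 (its C4 carries C6 of unit T; diphenylmethylene ketal retained; C4 epimers) | c1ccc(COc2ccc([C@H]3Oc4c(cc(C5OB(c6ccccc6)Oc6c5ccc5OC(c7ccccc7)(c7ccccc7)Oc65)c(OCc5ccccc5)c4OCc4ccccc4)C(=O)[C@@H]3OCc3ccccc3)cc2)cc1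
F5 | step 6 | (2S)-1-[3,4-bis(benzyloxy)-5-bromo-2-hydroxyphenyl]-3-[4-(benzyloxy)phenyl]-3-(benzylsulfanyl)-2-hydroxypropan-1-one (C3 epimers) | O=C([C@H](O)C(SCc1ccccc1)c1ccc(OCc2ccccc2)cc1)c1cc(Br)c(OCc2ccccc2)c(OCc2ccccc2)c1O
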